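**Strategy.** Each dihydrobenzofuran of the target is a 4-substituted 2,3-dihydrobenzofuran-6-ol: O1 sits on C7a, meta to the C6 hydroxyl, and C3a is para to that hydroxyl. Every fused benzene ring is therefore disconnected at O1–C7a to a plain 4-alkylphenol. In one flask, trivalent-iodine dearomatization of a tris(4-alkylphenol), 5-exo oxa-Michael addition of the three benzylic alcohols and loss of methanol re-form three arenes and close all three furan rings, among them the O1–C7a bond of the styryl-bearing ring. The precursor is an acyclic hexol (three phenols, three carbinols) whose six stereocentres come from three cycles of stereoretentive cross-coupling and asymmetric hydroboration of triarylethylenes.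

Key step: step 19

Abbreviations: TIPS = triisopropylsilyl; Bn = benzyl; Bpin = 4,4,5,5-tetramethyl-1,3,2-dioxaborolan-2-yl; IpcBH2 = monoisopinocampheylborane. DHB-1 is the terminal dihydrobenzofuran carrying the 3,5-dihydroxyphenyl group, DHB-2 the central one, DHB-3 the one carrying the stilbene.

Assumption (one remark on the chemistry): the facial sense of IpcBH2 is taken by analogy with 1-arylcycloalkenes (reagent from (+)-α-pinene gives the carbinol configuration drawn in 14); if the sense were the reverse, the two pinene antipodes would be exchanged between steps 8/14 and step 11.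

Step 1
Reactants: 1 4-hydroxybenzaldehyde
Product: 2 4-(TIPS-oxy)benzaldehyde
Conditions: TIPSCl, imidazole, DMF, rt
Reagents that add atoms: chlorotriisopropylsilane, CC(C)[Si](Cl)(C(C)C)C(C)C
Why: Imidazole-promoted O-silylation of a phenol; the TIPS ether should survive the aqueous base of the later couplings and is removed at the end by fluoride without acid.

Step 2
Reactants: 2 4-(TIPS-oxy)benzaldehyde
Product: 3 1-(2,2-dibromoethenyl)-4-(TIPS-oxy)benzene
Conditions: CBr4, PPh3, CH2Cl2, 0 °C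
Reagents that add atoms: carbon tetrabromide, BrC(Br)(Br)Br
Why: Ramirez dibromoolefination (first stage of the Corey–Fuchs reaction) of an aromatic aldehyde with the ylide formed from CBr4 and PPh3.

Step 3
Reactants: 4 4-bromo-3-chlorophenol
Product: 5 4-(benzyloxy)-1-bromo-2-chlorobenzene
Conditions: BnBr, K2CO3, DMF, rt
Reagents that add atoms: benzyl bromide, BrCc1ccccc1
Why: Williamson ether synthesis; the benzyl ether masks the future trigger phenol so that the later aryl-substituted alkenes cannot isomerize through quinone-methide tautomers.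

Step 4
Reactants: 5 4-(benzyloxy)-1-bromo-2-chlorobenzene; 3 1-(2,2-dibromoethenyl)-4-(TIPS-oxy)benzene
Product: 8 (Z)-bromoalkene [4-(benzyloxy)-1-{(Z)-1-bromo-2-[4-(TIPS-oxy)phenyl]ethenyl}-2-chlorobenzene], via aryllithium 6 (not isolated), via arylzinc chloride 7 (not isolated)
Conditions: n-BuLi, THF, −78 °C; ZnCl2, −78 °C → rt; then 3, PdCl2(DPEphos) (5 mol %), THF, rt
Reagents that add atoms: none
Why: Br/Li exchange and transmetalation to zinc, then Negishi coupling, which on a 1,1-dibromoalkene replaces selectively the bromine trans to the aryl group, so the (Z)-bromoalkene should form while the aryl chloride stays inert.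

Step 5
Reactants: 9 5-bromobenzene-1,3-diol
Product: 10 1-bromo-3,5-bis(TIPS-oxy)benzene
Conditions: TIPSCl, imidazole, DMF, rt
Reagents that add atoms: chlorotriisopropylsilane, CC(C)[Si](Cl)(C(C)C)C(C)C
Why: Double O-silylation of a resorcinol under the conditions of step 1.

Step 6
Reactants: 10 1-bromo-3,5-bis(TIPS-oxy)benzene
Product: 11 aryl boronate [2-{3,5-bis(TIPS-oxy)phenyl}-Bpin]
Conditions: B2pin2, PdCl2(dppf) (3 mol %), KOAc, 1,4-dioxane, 90 °C
Reagents that add atoms: bis(pinacolato)diboron, CC1(C)OB(OC1(C)C)B1OC(C)(C)C(C)(C)O1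
Why: Miyaura borylation of an unhindered aryl bromide.

Step 7
Reactants: 8 (Z)-bromoalkene; 11 aryl boronate
Product: 12 (E)-triarylethylene (4-silyloxyphenyl cis to the 3,5-bis(silyloxy)phenyl group)
Conditions: PdCl2(dppf) (5 mol %), aq. K2CO3, 1,4-dioxane, 85 °C
Reagents that add atoms: none
Why: Suzuki–Miyaura coupling of an alkenyl bromide proceeds with retention of alkene geometry, and the dppf-ligated catalyst should not touch the hindered aryl chloride.

Step 8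
Reactants: 12 (E)-triarylethylene
Product: 14 (1R,2R)-alcohol, via alkylborane 13 (not isolated)
Conditions: IpcBH2 [from (1R)-(+)-α-pinene] (2.5 equiv), THF, −25 °C → rt; then 3 M NaOH, 30% H2O2, 0 °C
Reagents that add atoms: hydrogen peroxide, OO
Why: Brown asymmetric hydroboration–oxidation: boron goes to the less substituted CH carbon, syn addition turns the alkene geometry into the relative configuration, the isopinocampheyl group selects the face (absolute configuration), and oxidation proceeds with retention.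

Step 9
Reactants: 14 (1R,2R)-alcohol
Product: 15 aryl boronate of 14 (Cl replaced by Bpin)
Conditions: B2pin2, Pd2(dba)3 (2 mol %), XPhos (8 mol %), KOAc, 1,4-dioxane, 100 °C
Reagents that add atoms: bis(pinacolato)diboron, CC1(C)OB(OC1(C)C)B1OC(C)(C)C(C)(C)O1
Why: Miyaura borylation of a hindered aryl chloride with the XPhos-ligated catalyst; KOAc does not ionize the neighbouring alcohol, so palladium-mediated C–O closure at the chlorine-bearing carbon (the wrong ring) should not compete.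

Step 10
Reactants: 15 aryl boronate; 8 (Z)-bromoalkene
Product: 16 second (E)-triarylethylene
Conditions: PdCl2(dppf) (10 mol %), aq. K2CO3, 1,4-dioxane, 85 °C
Reagents that add atoms: none
Why: Stereoretentive Suzuki–Miyaura coupling as in step 7, placing the ring of 15 cis to the new 4-silyloxyphenyl group.

Step 11
Reactants: 16 second (E)-triarylethylene
Product: 18 diol (new unit S,S), via alkylborane 17 (not isolated)
Conditions: IpcBH2 [from (1S)-(−)-α-pinene] (excess; the free hydroxyl consumes B–H), THF, −25 °C → rt; then 3 M NaOH, 30% H2O2, 0 °C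
Reagents that add atoms: hydrogen peroxide, OO
Why: The same syn hydroboration–oxidation with the antipodal reagent, so that reagent control should deliver the opposite (S,S) pair; diastereomers from incomplete control are separable here.

Step 12
Reactants: 18 diol
Product: 19 aryl boronate of 18 (Cl replaced by Bpin)
Conditions: B2pin2, Pd2(dba)3 (2 mol %), XPhos (8 mol %), KOAc, 1,4-dioxane, 100 °C
Reagents that add atoms: bis(pinacolato)diboron, CC1(C)OB(OC1(C)C)B1OC(C)(C)C(C)(C)O1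
Why: Miyaura borylation of the hindered aryl chloride as in step 9.

Step 13
Reactants: 19 aryl boronate; 8 (Z)-bromoalkene
Product: 20 third (E)-triarylethylene
Conditions: PdCl2(dppf) (10 mol %), aq. K2CO3, 1,4-dioxane, 85 °C
Reagents that add atoms: none
Why: Stereoretentive Suzuki–Miyaura coupling as in steps 7 and 10.

Step 14
Reactants: 20 third (E)-triarylethylene
Product: 22 triol (new unit R,R), via alkylborane 21 (not isolated)
Conditions: IpcBH2 [from (1R)-(+)-α-pinene] (excess), THF, −25 °C → rt; then 3 M NaOH, 30% H2O2, 0 °C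
Reagents that add atoms: hydrogen peroxide, OO
Why: Asymmetric syn hydroboration–oxidation as in step 8, the reagent again selecting the face that gives the (R,R) pair.

Step 15
Reactants: 22 triol
Product: 23 chloro hexol (three free phenols, three carbinols)
Conditions: H2 (1 atm), 5% Pd/C, EtOAc, rt
Reagents that add atoms: none
Why: Hydrogenolysis of aryl benzyl ethers on Pd/C is much faster in neutral ethyl acetate than cleavage of an electron-rich aryl C–Cl bond or of benzylic alcohols, and no alkene is left in the molecule.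

Step 16
Reactants: 24 3,4-dihydroxybenzaldehyde
Product: 25 3,4-bis(TIPS-oxy)benzaldehyde
Conditions: TIPSCl, imidazole, DMF, rt
Reagents that add atoms: chlorotriisopropylsilane, CC(C)[Si](Cl)(C(C)C)C(C)C
Why: Double O-silylation of a catechol under the conditions of step 1.

Step 17
Reactants: 25 3,4-bis(TIPS-oxy)benzaldehyde
Product: 26 (E)-alkenyl boronate
Conditions: CH2(Bpin)2, lithium 2,2,6,6-tetramethylpiperidide, THF, −78 °C → rt
Reagents that add atoms: bis(4,4,5,5-tetramethyl-1,3,2-dioxaborolan-2-yl)methane, CC1(C)OB(CB2OC(C)(C)C(C)(C)O2)OC1(C)C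
Why: Boron–Wittig olefination of an aldehyde with the lithiated bis(boryl)methane gives the (E)-alkenyl boronate by syn B–O elimination.

Step 18
Reactants: 23 chloro hexol; 26 (E)-alkenyl boronate
Product: 27 stilbene hexol
Conditions: Pd(OAc)2 (5 mol %), SPhos (10 mol %), K3PO4, toluene/H2O, 90 °C
Reagents that add atoms: none
Why: Suzuki–Miyaura coupling of an aryl chloride with the electron-rich biaryl phosphine SPhos, which activates hindered electron-rich C–Cl bonds; the alkenyl boronate couples with retention of the (E) geometry.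

Step 19
Reactants: 27 stilbene hexol
Product: 30 heptakis-TIPS ether of the target, via tris-quinol ether 28 (not isolated), via tris-oxa-Michael adduct 29 (not isolated)
Conditions: PhI(OAc)2 (3.3 equiv), MeOH/CH2Cl2, −10 °C; NaHCO3 wash, solvent switch; then TsOH·H2O (0.3 equiv), CH2Cl2, 0 °C → rt
Reagents that add atoms: none
Why: Ligand exchange of each free phenol at trivalent iodine and attack of methanol at the para carbon C3a should give three 4-alkyl-4-methoxycyclohexa-2,5-dienones (28); under TsOH each benzylic hydroxyl adds to the unsubstituted enone carbon C7a, and loss of methanol from C3a with tautomerization restores the arene, so each new bond is O1–C7a. The closest known reaction type is the oxidative dearomatization/hetero-Michael/rearomatization route to meta-functionalized phenols, as in the cyclization of tyrosol-type quinols to 2,3-dihydrobenzofuran-6-ols. Each of the three furan rings closes by 5-exo-trig oxa-Michael addition to a cis-fused bicycle that then aromatizes. No lasting stereocentre is formed: C2 and C3 of every ring keep the configuration set by hydroboration because no bond to them is broken, and the transient C3a/C7a centres vanish on aromatization. The step needs chemoselectivity for the three free phenols (all other phenols are silyl ethers, and phenols exchange at iodine far faster than the stilbene reacts) and regioselectivity for C7a over C4 (C4 is fully substituted; addition there is reversible and cannot lead to an arene).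

Step 20
Reactants: 30 heptakis-TIPS ether
Product: 31 CNP0099535.1 (target)
Conditions: Bu4NF (8 equiv), AcOH (8 equiv), THF, 0 °C → rt, argon
Reagents that add atoms: none
Why: Buffered fluoride cleaves the seven aryl silyl ethers without acid, which should leave the acid-sensitive stilbene and the benzylic C–O bonds of the dihydrobenzofurans untouched.

**Compound list**

1 | 4-hydroxybenzaldehyde | O=Cc1ccc(O)cc1 | starting material
2 | 4-[(triisopropylsilyl)oxy]benzaldehyde | O=Cc1ccc(O[Si](C(C)C)(C(C)C)C(C)C)cc1 | intermediate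
3 | 1-(2,2-dibromoethenyl)-4-[(triisopropylsilyl)oxy]benzene | BrC(Br)=Cc1ccc(O[Si](C(C)C)(C(C)C)C(C)C)cc1 | intermediate
4 | 4-bromo-3-chlorophenol | Oc1ccc(Br)c(Cl)c1 | starting material
5 | 4-(benzyloxy)-1-bromo-2-chlorobenzene | Brc1ccc(OCc2ccccc2)cc1Cl | intermediate
6 | [4-(benzyloxy)-2-chlorophenyl]lithium | [Li]c1ccc(OCc2ccccc2)cc1Cl | intermediate (not isolated)
7 | [4-(benzyloxy)-2-chlorophenyl]zinc chloride | Cl[Zn]c1ccc(OCc2ccccc2)cc1Cl | intermediate (not isolated)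
8 | 4-(benzyloxy)-1-[(Z)-1-bromo-2-{4-[(triisopropylsilyl)oxy]phenyl}ethenyl]-2-chlorobenzene | Br/C(=C\c1ccc(O[Si](C(C)C)(C(C)C)C(C)C)cc1)c1ccc(OCc2ccccc2)cc1Cl | intermediate
9 | 5-bromobenzene-1,3-diol | Oc1cc(O)cc(Br)c1 | starting material
10 | 1-bromo-3,5-bis[(triisopropylsilyl)oxy]benzene | Brc1cc(O[Si](C(C)C)(C(C)C)C(C)C)cc(O[Si](C(C)C)(C(C)C)C(C)C)c1 | intermediate
11 | 2-{3,5-bis[(triisopropylsilyl)oxy]phenyl}-4,4,5,5-tetramethyl-1,3,2-dioxaborolane | CC1(C)OB(OC1(C)C)c1cc(O[Si](C(C)C)(C(C)C)C(C)C)cc(O[Si](C(C)C)(C(C)C)C(C)C)c1 | intermediate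
12 | (E)-1-[4-(benzyloxy)-2-chlorophenyl]-1-{3,5-bis[(triisopropylsilyl)oxy]phenyl}-2-{4-[(triisopropylsilyl)oxy]phenyl}ethene (4-silyloxyphenyl cis to the 3,5-bis(silyloxy)phenyl group) | CC(C)[Si](C(C)C)(C(C)C)Oc1cc(O[Si](C(C)C)(C(C)C)C(C)C)cc(c1)/C(=C\c1ccc(O[Si](C(C)C)(C(C)C)C(C)C)cc1)c1ccc(OCc2ccccc2)cc1Cl | intermediate
13 | B-isopinocampheyl alkylborane from 12 (boron on the future carbinol carbon; Ipc from (+)-α-pinene) | Clc1cc(OCc2ccccc2)ccc1[C@@H](c1cc(O[Si](C(C)C)(C(C)C)C(C)C)cc(O[Si](C(C)C)(C(C)C)C(C)C)c1)[C@H](c1ccc(O[Si](C(C)C)(C(C)C)C(C)C)cc1)[BH][C@@H]1C[C@@H]2C[C@H]([C@H]1C)C2(C)C | intermediate (not isolated)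
14 | (1R,2R)-2-[4-(benzyloxy)-2-chlorophenyl]-2-{3,5-bis[(triisopropylsilyl)oxy]phenyl}-1-{4-[(triisopropylsilyl)oxy]phenyl}ethan-1-ol | O[C@@H](c1ccc(O[Si](C(C)C)(C(C)C)C(C)C)cc1)[C@H](c1cc(O[Si](C(C)C)(C(C)C)C(C)C)cc(O[Si](C(C)C)(C(C)C)C(C)C)c1)c1ccc(OCc2ccccc2)cc1Cl | intermediate
15 | pinacol boronate of 14 (Cl replaced by Bpin; stereocentres unchanged) | O[C@@H](c1ccc(O[Si](C(C)C)(C(C)C)C(C)C)cc1)[C@H](c1cc(O[Si](C(C)C)(C(C)C)C(C)C)cc(O[Si](C(C)C)(C(C)C)C(C)C)c1)c1ccc(OCc2ccccc2)cc1B1OC(C)(C)C(C)(C)O1 | intermediate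
16 | second triarylethylene: 14 with Cl replaced by the (E)-1-[4-(benzyloxy)-2-chlorophenyl]-2-{4-[(triisopropylsilyl)oxy]phenyl}ethenyl group (ring of 14 cis to the new 4-silyloxyphenyl group; first unit 1R,2R) | O[C@@H](c1ccc(O[Si](C(C)C)(C(C)C)C(C)C)cc1)[C@H](c1cc(O[Si](C(C)C)(C(C)C)C(C)C)cc(O[Si](C(C)C)(C(C)C)C(C)C)c1)c1ccc(OCc2ccccc2)cc1/C(=C\c1ccc(O[Si](C(C)C)(C(C)C)C(C)C)cc1)c1ccc(OCc2ccccc2)cc1Cl | intermediate
17 | B-isopinocampheyl alkylborane from 16 (Ipc from (−)-α-pinene) | O[C@@H](c1ccc(O[Si](C(C)C)(C(C)C)C(C)C)cc1)[C@H](c1cc(O[Si](C(C)C)(C(C)C)C(C)C)cc(O[Si](C(C)C)(C(C)C)C(C)C)c1)c1ccc(OCc2ccccc2)cc1[C@H]([C@@H](c1ccc(O[Si](C(C)C)(C(C)C)C(C)C)cc1)[BH][C@H]1C[C@H]2C[C@@H]([C@@H]1C)C2(C)C)c1ccc(OCc2ccccc2)cc1Cl | intermediate (not isolated)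
18 | diol: 14 with Cl replaced by the (1S,2S)-1-[4-(benzyloxy)-2-chlorophenyl]-2-hydroxy-2-{4-[(triisopropylsilyl)oxy]phenyl}ethyl group (first unit 1R,2R) | O[C@@H](c1ccc(O[Si](C(C)C)(C(C)C)C(C)C)cc1)[C@H](c1cc(O[Si](C(C)C)(C(C)C)C(C)C)cc(O[Si](C(C)C)(C(C)C)C(C)C)c1)c1ccc(OCc2ccccc2)cc1[C@H]([C@@H](c1ccc(O[Si](C(C)C)(C(C)C)C(C)C)cc1)O)c1ccc(OCc2ccccc2)cc1Cl | intermediate
19 | pinacol boronate of 18 (Cl replaced by Bpin; stereocentres unchanged in space) | O[C@@H](c1ccc(O[Si](C(C)C)(C(C)C)C(C)C)cc1)[C@H](c1cc(O[Si](C(C)C)(C(C)C)C(C)C)cc(O[Si](C(C)C)(C(C)C)C(C)C)c1)c1ccc(OCc2ccccc2)cc1[C@H]([C@@H](c1ccc(O[Si](C(C)C)(C(C)C)C(C)C)cc1)O)c1ccc(OCc2ccccc2)cc1B1OC(C)(C)C(C)(C)O1 | intermediate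
20 | third triarylethylene: 18 with Cl replaced by the (E)-1-[4-(benzyloxy)-2-chlorophenyl]-2-{4-[(triisopropylsilyl)oxy]phenyl}ethenyl group (ring of 18 cis to the new 4-silyloxyphenyl group; stereocentres unchanged in space) | O[C@@H](c1ccc(O[Si](C(C)C)(C(C)C)C(C)C)cc1)[C@H](c1cc(O[Si](C(C)C)(C(C)C)C(C)C)cc(O[Si](C(C)C)(C(C)C)C(C)C)c1)c1ccc(OCc2ccccc2)cc1[C@H]([C@@H](c1ccc(O[Si](C(C)C)(C(C)C)C(C)C)cc1)O)c1ccc(OCc2ccccc2)cc1/C(=C\c1ccc(O[Si](C(C)C)(C(C)C)C(C)C)cc1)c1ccc(OCc2ccccc2)cc1Cl | intermediate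
21 | B-isopinocampheyl alkylborane from 20 (Ipc from (+)-α-pinene) | O[C@@H](c1ccc(O[Si](C(C)C)(C(C)C)C(C)C)cc1)[C@H](c1cc(O[Si](C(C)C)(C(C)C)C(C)C)cc(O[Si](C(C)C)(C(C)C)C(C)C)c1)c1ccc(OCc2ccccc2)cc1[C@H]([C@@H](c1ccc(O[Si](C(C)C)(C(C)C)C(C)C)cc1)O)c1ccc(OCc2ccccc2)cc1[C@@H]([C@H](c1ccc(O[Si](C(C)C)(C(C)C)C(C)C)cc1)[BH][C@@H]1C[C@@H]2C[C@H]([C@H]1C)C2(C)C)c1ccc(OCc2ccccc2)cc1Cl | intermediate (not isolated)
22 | triol: 18 with Cl replaced by the (1R,2R)-1-[4-(benzyloxy)-2-chlorophenyl]-2-hydroxy-2-{4-[(triisopropylsilyl)oxy]phenyl}ethyl group (older stereocentres unchanged in space) | O[C@@H](c1ccc(O[Si](C(C)C)(C(C)C)C(C)C)cc1)[C@H](c1cc(O[Si](C(C)C)(C(C)C)C(C)C)cc(O[Si](C(C)C)(C(C)C)C(C)C)c1)c1ccc(OCc2ccccc2)cc1[C@H]([C@@H](c1ccc(O[Si](C(C)C)(C(C)C)C(C)C)cc1)O)c1ccc(OCc2ccccc2)cc1[C@@H]([C@H](c1ccc(O[Si](C(C)C)(C(C)C)C(C)C)cc1)O)c1ccc(OCc2ccccc2)cc1Cl | intermediate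
23 | chloro hexol: 22 with the three benzyl ethers replaced by free phenols (stereocentres unchanged in space) | O[C@@H](c1ccc(O[Si](C(C)C)(C(C)C)C(C)C)cc1)[C@H](c1cc(O[Si](C(C)C)(C(C)C)C(C)C)cc(O[Si](C(C)C)(C(C)C)C(C)C)c1)c1ccc(O)cc1[C@H]([C@@H](c1ccc(O[Si](C(C)C)(C(C)C)C(C)C)cc1)O)c1ccc(O)cc1[C@@H]([C@H](c1ccc(O[Si](C(C)C)(C(C)C)C(C)C)cc1)O)c1ccc(O)cc1Cl | intermediate
24 | 3,4-dihydroxybenzaldehyde | O=Cc1ccc(O)c(O)c1 | starting material
25 | 3,4-bis[(triisopropylsilyl)oxy]benzaldehyde | O=Cc1ccc(O[Si](C(C)C)(C(C)C)C(C)C)c(O[Si](C(C)C)(C(C)C)C(C)C)c1 | intermediate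
26 | 2-[(E)-2-{3,4-bis[(triisopropylsilyl)oxy]phenyl}ethenyl]-4,4,5,5-tetramethyl-1,3,2-dioxaborolane | CC1(C)OB(OC1(C)C)/C=C/c1ccc(O[Si](C(C)C)(C(C)C)C(C)C)c(O[Si](C(C)C)(C(C)C)C(C)C)c1 | intermediate
27 | stilbene hexol: 23 with Cl replaced by the (E)-2-{3,4-bis[(triisopropylsilyl)oxy]phenyl}ethenyl group | O[C@@H](c1ccc(O[Si](C(C)C)(C(C)C)C(C)C)cc1)[C@H](c1cc(O[Si](C(C)C)(C(C)C)C(C)C)cc(O[Si](C(C)C)(C(C)C)C(C)C)c1)c1ccc(O)cc1[C@H]([C@@H](c1ccc(O[Si](C(C)C)(C(C)C)C(C)C)cc1)O)c1ccc(O)cc1[C@@H]([C@H](c1ccc(O[Si](C(C)C)(C(C)C)C(C)C)cc1)O)c1ccc(O)cc1/C=C/c1ccc(O[Si](C(C)C)(C(C)C)C(C)C)c(O[Si](C(C)C)(C(C)C)C(C)C)c1 | intermediate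
28 | tris(4-methoxycyclohexa-2,5-dien-1-one) from 27 (each phenol ring oxidized at its para carbon; epimer mixture at the three methoxy-bearing carbons) | O[C@@H](c1ccc(O[Si](C(C)C)(C(C)C)C(C)C)cc1)[C@H](c1cc(O[Si](C(C)C)(C(C)C)C(C)C)cc(O[Si](C(C)C)(C(C)C)C(C)C)c1)C1(OC)C=CC(=O)C=C1[C@H]([C@@H](c1ccc(O[Si](C(C)C)(C(C)C)C(C)C)cc1)O)C1(OC)C=CC(=O)C=C1[C@@H]([C@H](c1ccc(O[Si](C(C)C)(C(C)C)C(C)C)cc1)O)C1(OC)C=CC(=O)C=C1/C=C/c1ccc(O[Si](C(C)C)(C(C)C)C(C)C)c(O[Si](C(C)C)(C(C)C)C(C)C)c1 | intermediate (not isolated)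
29 | tris(cis-fused 3a-methoxy-3,3a,7,7a-tetrahydro-1-benzofuran-6(2H)-one) from 28 | O2[C@@H](c1ccc(O[Si](C(C)C)(C(C)C)C(C)C)cc1)[C@H](c1cc(O[Si](C(C)C)(C(C)C)C(C)C)cc(O[Si](C(C)C)(C(C)C)C(C)C)c1)C1(OC)C2CC(=O)C=C1[C@H]([C@@H](c1ccc(O[Si](C(C)C)(C(C)C)C(C)C)cc1)O3)C1(OC)C3CC(=O)C=C1[C@@H]([C@H](c1ccc(O[Si](C(C)C)(C(C)C)C(C)C)cc1)O4)C1(OC)C4CC(=O)C=C1/C=C/c1ccc(O[Si](C(C)C)(C(C)C)C(C)C)c(O[Si](C(C)C)(C(C)C)C(C)C)c1 | intermediate (not isolated)
30 | heptakis-TIPS ether of the target: DHB-1 (2R,3R), DHB-2 (2S,3S), DHB-3 (2R,3R), all trans; the three C6 hydroxyls free | O2[C@@H](c1ccc(O[Si](C(C)C)(C(C)C)C(C)C)cc1)[C@H](c1cc(O[Si](C(C)C)(C(C)C)C(C)C)cc(O[Si](C(C)C)(C(C)C)C(C)C)c1)c1c2cc(O)cc1[C@H]([C@@H](c1ccc(O[Si](C(C)C)(C(C)C)C(C)C)cc1)O3)c1c3cc(O)cc1[C@@H]([C@H](c1ccc(O[Si](C(C)C)(C(C)C)C(C)C)cc1)O4)c1c4cc(O)cc1/C=C/c1ccc(O[Si](C(C)C)(C(C)C)C(C)C)c(O[Si](C(C)C)(C(C)C)C(C)C)c1 | intermediate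
31 | CNP0099535.1: (2R,3R)-3-(3,5-dihydroxyphenyl)-2-(4-hydroxyphenyl)-2,3-dihydrobenzofuran-6-ol (DHB-1) joined through C4 to C3 of the (2S,3S)-2-(4-hydroxyphenyl)-2,3-dihydrobenzofuran-6-ol (DHB-2), which is joined through its C4 to C3 of the (2R,3R)-2-(4-hydroxyphenyl)-4-[(E)-3,4-dihydroxystyryl]-2,3-dihydrobenzofuran-6-ol (DHB-3) | O2[C@@H](c1ccc(O)cc1)[C@H](c1cc(O)cc(O)c1)c1c2cc(O)cc1[C@H]([C@@H](c1ccc(O)cc1)O3)c1c3cc(O)cc1[C@@H]([C@H](c1ccc(O)cc1)O4)c1c4cc(O)cc1/C=C/c1ccc(O)c(O)c1 | target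

**Totals.** 20 steps in all. Longest linear sequence: 15 steps (1 → 2 → 3 → 8 → 12 → 14 → 15 → 16 → 18 → 19 → 20 → 22 → 23 → 27 → 30 → 31).

**Steps most likely to fail, with fallbacks**

Step 19 (key step). Capture of the oxidized phenol at the crowded para carbon C3a may lose out to loss of the neighbouring benzylic proton (quinone methide formation) or to C–C fragmentation of the hydroxyalkyl side chain. The excess oxidant may also attack the stilbene, and three such events must all succeed in one molecule. The fallback sets out from 27 and returns at 30. The three phenolates are oxygenated in the dark with singlet oxygen generated from KHSO5 (as 2KHSO5·KHSO4·K2SO4) and NaHCO3 in aqueous MeCN, a cycloaddition-type oxygenation without cationic intermediates, which should give the tris(4-hydroperoxycyclohexa-2,5-dienone) F1. Reduction with Me2S should give the tris(p-quinol) F2. TsOH·H2O in CH2Cl2 should then bring about the three oxa-Michael additions and dehydrations to 30.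

Step 8 (the same concern holds for steps 11 and 14). The bulky chiral borane may add sluggishly to the hindered triarylethylene or with poor facial selectivity; this would erode enantiomeric purity here and give diastereomer mixtures in the later cycles. The fallback sets out from 12 and returns at 14. Hydroboration–oxidation with BH3·SMe2 gives the racemic anti alcohol, that is 14 together with its enantiomer, the (1S,2S)-alcohol F3. Dess–Martin oxidation of the mixture gives the α,α-diaryl ketone F4, whose α-centre epimerizes readily. Asymmetric transfer hydrogenation under dynamic kinetic resolution with RuCl[(R,R)-TsDPEN](p-cymene) and HCO2H/Et3N should set the (R)-carbinol and, with the ortho-chloroaryl group acting as the large α-substituent, the anti (1R,2R) isomer 14; any syn isomer would be removed by chromatography.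

Step 18. Oxidative addition into the hindered C–Cl bond of a ring that becomes a phenoxide under the basic conditions may be slow, so that protodeboronation of the alkenyl boronate and silyl ether cleavage in hot aqueous base take over. The fallback sets out from 23 and returns at 27 by reversing the polarity. Miyaura borylation of 23 under the weak-base conditions of steps 9 and 12 (B2pin2, Pd2(dba)3, XPhos, KOAc) should give the aryl pinacol boronate F5. Boronate 26 is converted with NaOH and then I2 (iododeboronation with retention) into the (E)-alkenyl iodide F6. Coupling of F5 with F6 using PdCl2(dppf) and aq. K2CO3 at 40 °C should then give 27.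

**Further compounds**

F1 | step 19 | tris(4-hydroperoxycyclohexa-2,5-dien-1-one) from 27 | O[C@@H](c1ccc(O[Si](C(C)C)(C(C)C)C(C)C)cc1)[C@H](c1cc(O[Si](C(C)C)(C(C)C)C(C)C)cc(O[Si](C(C)C)(C(C)C)C(C)C)c1)C1(OO)C=CC(=O)C=C1[C@H]([C@@H](c1ccc(O[Si](C(C)C)(C(C)C)C(C)C)cc1)O)C1(OO)C=CC(=O)C=C1[C@@H]([C@H](c1ccc(O[Si](C(C)C)(C(C)C)C(C)C)cc1)O)C1(OO)C=CC(=O)C=C1/C=C/c1ccc(O[Si](C(C)C)(C(C)C)C(C)C)c(O[Si](C(C)C)(C(C)C)C(C)C)c1
F2 | step 19 | tris(4-hydroxycyclohexa-2,5-dien-1-one) (tris-p-quinol) from F1 | O[C@@H](c1ccc(O[Si](C(C)C)(C(C)C)C(C)C)cc1)[C@H](c1cc(O[Si](C(C)C)(C(C)C)C(C)C)cc(O[Si](C(C)C)(C(C)C)C(C)C)c1)C1(O)C=CC(=O)C=C1[C@H]([C@@H](c1ccc(O[Si](C(C)C)(C(C)C)C(C)C)cc1)O)C1(O)C=CC(=O)C=C1[C@@H]([C@H](c1ccc(O[Si](C(C)C)(C(C)C)C(C)C)cc1)O)C1(O)C=CC(=O)C=C1/C=C/c1ccc(O[Si](C(C)C)(C(C)C)C(C)C)c(O[Si](C(C)C)(C(C)C)C(C)C)c1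
F3 | step 8 | (1S,2S)-2-[4-(benzyloxy)-2-chlorophenyl]-2-{3,5-bis[(triisopropylsilyl)oxy]phenyl}-1-{4-[(triisopropylsilyl)oxy]phenyl}ethan-1-ol (enantiomer of 14) | O[C@H](c1ccc(O[Si](C(C)C)(C(C)C)C(C)C)cc1)[C@@H](c1cc(O[Si](C(C)C)(C(C)C)C(C)C)cc(O[Si](C(C)C)(C(C)C)C(C)C)c1)c1ccc(OCc2ccccc2)cc1Cl
F4 | step 8 | 2-[4-(benzyloxy)-2-chlorophenyl]-2-{3,5-bis[(triisopropylsilyl)oxy]phenyl}-1-{4-[(triisopropylsilyl)oxy]phenyl}ethan-1-one (racemic, labile α-centre) | O=C(c1ccc(O[Si](C(C)C)(C(C)C)C(C)C)cc1)C(c1cc(O[Si](C(C)C)(C(C)C)C(C)C)cc(O[Si](C(C)C)(C(C)C)C(C)C)c1)c1ccc(OCc2ccccc2)cc1Cl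
F5 | step 18 | pinacol boronate of 23 (Cl replaced by Bpin) | O[C@@H](c1ccc(O[Si](C(C)C)(C(C)C)C(C)C)cc1)[C@H](c1cc(O[Si](C(C)C)(C(C)C)C(C)C)cc(O[Si](C(C)C)(C(C)C)C(C)C)c1)c1ccc(O)cc1[C@H]([C@@H](c1ccc(O[Si](C(C)C)(C(C)C)C(C)C)cc1)O)c1ccc(O)cc1[C@@H]([C@H](c1ccc(O[Si](C(C)C)(C(C)C)C(C)C)cc1)O)c1ccc(O)cc1B1OC(C)(C)C(C)(C)O1
F6 | step 18 | 4-[(E)-2-iodoethenyl]-1,2-bis[(triisopropylsilyl)oxy]benzene | I/C=C/c1ccc(O[Si](C(C)C)(C(C)C)C(C)C)c(O[Si](C(C)C)(C(C)C)C(C)C)c1
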